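Read the ochre run first, since our flask is the same reaction with 13 mM of starting material in place of 26 mM.

| flask | starting material | remark | time |
|---|---|---|---|
| ochre | 26 mM | run made earlier |  |
| flask | 13 mM |  | 80 min |

ochre run (percent of the starting material charged)

| time / min | target / % | isomer of the product / % | starting material / % |
|---|---|---|---|
| 0.667 | 12 | 8 | 82 |
| 1.33 | 19 | 9 | 72 |
| 2.50 | 32 | 17 | 50 |
| 4.00 | 43 | 26 | 33 |
| 8.00 | 56 | 31 | 14 |

(standard deviation of a reading: 1.5 percentage points)

- ratio of target to isomer of the product at 5.0 s
- ratio of target to isomer of the product at 80 min
- which of target and isomer of the product there is more of at 80 min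

- the earlier runs were read with a standard deviation of 1.5 percentage points
- a reading or a percentage of target counts all its forms, free or not

The ochre run had starting material at half of its charge at 2.50 min, so a first-order fall gives a time constant of 3.61 min. Summing each product's readings and dividing gives 1.78. We call this the early ratio, the rate of making target over the rate of making isomer, which is a selectivity factor.

Now an oddity. At 5.0 s our flask has run 0.0231 time constants, so 2.28% of the starting material has reacted. The isomer's part, 0.821%, is smaller than the scatter of 1.5 percentage points, and yet we state a ratio there. This is sound: two amounts growing from zero stand at the ratio of their rates, however small they are, and scatter belongs to readings, not to rates. If both channels have the same order, the charge cancels, so we expect 1.78 in this flask. At the other end, 80 min is 22.2 time constants, far beyond the ochre run's last reading at 8.00 min, so we carry the same number there with less trust.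

The forecast gave 1.8 at 5.0 s and 1.8 at 80 min, with target ahead, warning that “a rate near 0.01 per min would be invisible”.

The flask gives 1.63 at 5.0 s and 3.41 at 80 min, with target ahead.

    starting material ⇌ isomer of the product (K = 28.0, k = 0.110 /min)
    starting material ⇌ target (K = 13.0, k = 0.180 /min)
    target ⇌ isomer of the product (k = 0.0230 /min)
    crystals ⇌ target, rate k4*(cs4 - [target]) while solid is left; crystals form when [target] > cs4 (solubility = 0.770 mM, k = 2.10 /min)

The time constant 3.61 min is shorter than the 43.5 min of the step between target and isomer. In this flask the ratio keeps rising after starting material is down to 0.693% at 40.0 min, reaching 2.09 times the flask's own value at 5.0 s by 80 min. In the neighbour flask, charged with 7.8 mM, the early ratio again gives 1.78 at 5.0 s. That flask computes to 1.63 there and 2.55 at 80 min.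

The data are simulated from invented constants; the scatter is artificial.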